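Ring C (the outer ring whose methoxy is para to its butyryl; c1 bridge carbon, c2 C–OH, c3 butyryl carbon, c4 C–OH, c5 C–Me, c6 C–OMe) is cut at c1–c2 and c3–c4. Its c4–c5–c6 edge is the enol methyl ether of a 2-methyl-3-oxo ester and its c2–c3 edge an alkoxy ynone, so one cycloaddition–aromatization of a 1,3-dimethoxy-1-silyloxydiene with 1-(benzyloxy)hex-1-yn-3-one should close ring C with butyryl, methyl and the lone methyl ether in place. The diene carries at its terminus the benzyl-protected ring B–CH2–ring A unit, still without butyryl groups; hydrogenolysis and twofold C-butyrylation of the two remaining ring CH positions complete the target.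

Key step: step 15

Remarks on the chemistry (assumptions):
- Ring B is the central ring and ring A the outer ring whose methoxy is para to its bridge carbon. "Ar" in the names below is 3-{[2,6-bis(benzyloxy)-4-methoxy-3-methylphenyl]methyl}-2,4,6-tris(benzyloxy)phenyl, that is tribenzylated ring B carrying the dibenzylated ring A arm.
- The ynone oxygen is carried as a benzyl ether, not as the ethyl ether that commercial ethoxyacetylene would give. After the annulation the c4 hydroxyl is free and would tie up the ketone as a boron chelate, so chelation-assisted BCl3 cleavage of a c2 ethyl ether beside two hindered methyl ethers could not be relied on. With benzyl, one neutral hydrogenolysis frees every hydroxyl, at the price of one extra step.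
- A 2,4,6-trialkoxybenzyl bromide (prone to ionize and self-alkylate) is avoided; the same C–C bond is made by dianion aldol addition and ionic deoxygenation.
- The target is achiral. The stereocentres of 10, 16, 17 and 26 are transient and uncontrolled.
- Compounds 1, 6, 14, 21, trichloroethylene and N-methoxy-N-methylbutanamide are taken as purchased.

Step 1
Reactants: 1 2-methylphloroglucinol (2-methylbenzene-1,3,5-triol)
Product: 3 2,4,6-trihydroxy-3-methylbenzaldehyde, via iminium chloride 2 (not isolated)
Conditions: POCl3 (1.1 equiv), DMF, EtOAc, 0 °C → rt; then H2O, 60 °C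
Reagents that add atoms: N,N-dimethylformamide CN(C)C=O; water O
Why: Vilsmeier–Haack formylation of a very electron-rich arene whose two free ring carbons are equivalent, so only one monoaldehyde can form and the iminium salt should resist a second attack.

Step 2
Reactants: 3 2,4,6-trihydroxy-3-methylbenzaldehyde
Product: 4 2,6-dihydroxy-4-methoxy-3-methylbenzaldehyde
Conditions: Me2SO4 (1.0 equiv), K2CO3 (1.0 equiv), acetone, rt
Reagents that add atoms: dimethyl sulfate COS(=O)(=O)OC
Why: Williamson etherification under limiting base should fall on the hydroxyl para to the formyl group, which is the most acidic one and the only one not held in a hydrogen bond to the carbonyl.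

Step 3
Reactants: 4 2,6-dihydroxy-4-methoxy-3-methylbenzaldehyde
Product: 5 2,6-bis(benzyloxy)-4-methoxy-3-methylbenzaldehyde
Conditions: BnBr (2.4 equiv), K2CO3, DMF, 60 °C
Reagents that add atoms: benzyl bromide BrCc1ccccc1
Why: Williamson etherification of the two remaining chelated phenols, which should go to completion with excess halide on warming in DMF.

Step 4
Reactants: 6 phloroglucinol (benzene-1,3,5-triol)
Product: 7 1,3,5-tris(benzyloxy)benzene
Conditions: BnBr (3.3 equiv), K2CO3, DMF, rt → 50 °C
Reagents that add atoms: benzyl bromide BrCc1ccccc1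
Why: Threefold Williamson etherification, a standard preparation of this ether in which C-benzylated by-products are removed by crystallization.

Step 5
Reactants: 7 1,3,5-tris(benzyloxy)benzene
Product: 8 1,3,5-tris(benzyloxy)-2,4-dibromobenzene
Conditions: NBS (2.0 equiv), CH2Cl2, −20 → 0 °C
Reagents that add atoms: N-bromosuccinimide O=C1CCC(=O)N1Br
Why: Electrophilic aromatic bromination of three equivalent positions should stop at the dibromide with two equivalents, because each bromine deactivates the ring and the last position is the most hindered.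

Step 6
Reactants: 8 1,3,5-tris(benzyloxy)-2,4-dibromobenzene; 5 2,6-bis(benzyloxy)-4-methoxy-3-methylbenzaldehyde
Product: 10 [2,6-bis(benzyloxy)-4-methoxy-3-methylphenyl][2,4,6-tris(benzyloxy)-3-bromophenyl]methanol (racemic), via aryllithium 9 (not isolated)
Conditions: n-BuLi (1.0 equiv), THF, −78 °C; then 5, −78 → −30 °C; aq. NH4Cl
Reagents that add atoms: none
Why: Bromine–lithium exchange outruns proton transfer at −78 °C and one equivalent should exchange one of the two equivalent bromides, after which 1,2-addition to the aldehyde gives the benzhydrol, whose uncontrolled carbinol stereocentre is removed in step 7.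

Step 7
Reactants: 10 [2,6-bis(benzyloxy)-4-methoxy-3-methylphenyl][2,4,6-tris(benzyloxy)-3-bromophenyl]methanol
Product: 11 2-{[2,6-bis(benzyloxy)-4-methoxy-3-methylphenyl]methyl}-1,3,5-tris(benzyloxy)-4-bromobenzene (ArBr)
Conditions: Et3SiH (3 equiv), TFA (5 equiv), CH2Cl2, 0 °C
Reagents that add atoms: none
Why: Ionic hydrogenation, in which TFA ionizes the doubly benzylic alcohol to a cation stabilized by five ortho/para alkoxy groups and the silane delivers hydride.

Step 8
Reactants: 11 ArBr
Product: 13 3-{[2,6-bis(benzyloxy)-4-methoxy-3-methylphenyl]methyl}-2,4,6-tris(benzyloxy)benzaldehyde (ArCHO), via aryllithium 12 (not isolated)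
Conditions: n-BuLi (1.1 equiv), THF, −78 °C; DMF (3 equiv), −78 → 0 °C; aq. NH4Cl
Reagents that add atoms: N,N-dimethylformamide CN(C)C=O
Why: Bromine–lithium exchange followed by Bouveault-type formylation with DMF, which places the aldehyde only where the bromine stood and so never has to distinguish the free ring carbons of rings B and A.

Step 9
Reactants: 13 ArCHO; 14 methyl 2-methyl-3-oxobutanoate
Product: 16 methyl 5-Ar-5-hydroxy-2-methyl-3-oxopentanoate (mixture of diastereomers), via sodium lithium dianion 15 (not isolated)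
Conditions: 14 (1.5 equiv), NaH, THF, 0 °C; n-BuLi, 0 °C; then 13, −78 → −40 °C; aq. NH4Cl
Reagents that add atoms: none
Why: Acetoacetate dianion aldol addition, in which the terminal carbanion is the more nucleophilic site and the aldehyde cannot enolize; the two new stereocentres are formed without control because both disappear in steps 10 and 11.

Step 10
Reactants: 16 methyl 5-Ar-5-hydroxy-2-methyl-3-oxopentanoate
Product: 17 methyl 5-Ar-2-methyl-3-oxopentanoate (racemic)
Conditions: Et3SiH (5 equiv), TFA (10 equiv), CH2Cl2, −20 → 0 °C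
Reagents that add atoms: none
Why: Ionic deoxygenation of a 2,4,6-trialkoxybenzylic alcohol, whose cation forms readily and is intercepted by excess silane (any enone from elimination is reduced to the same product), while the keto ester is inert to these conditions.

Step 11
Reactants: 17 methyl 5-Ar-2-methyl-3-oxopentanoate
Product: 18 methyl (2E)-5-Ar-3-methoxy-2-methylpent-2-enoate
Conditions: NaH, THF/DMPU, 0 °C; Me2SO4, 0 °C → rt
Reagents that add atoms: dimethyl sulfate COS(=O)(=O)OC
Why: O-alkylation of a keto ester enolate, favoured by the hard electrophile, the dipolar medium and the quaternary centre that C-methylation would require; the E isomer is expected, and either isomer gives the same dienolate in step 12.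

Step 12
Reactants: 18 methyl (2E)-5-Ar-3-methoxy-2-methylpent-2-enoate
Product: 20 (1Z,3Z)-5-Ar-1,3-dimethoxy-2-methyl-1-(trimethylsilyloxy)penta-1,3-diene, via lithium dienolate 19 (not isolated)
Conditions: LiN(iPr)2 (1.2 equiv), THF, −78 °C; Me3SiCl, −78 → 0 °C; hexane, filtration, used crude
Reagents that add atoms: chlorotrimethylsilane C[Si](C)(C)Cl
Why: Carbonyl-directed deprotonation at C4 gives the extended ester dienolate and O-silylation gives the vinylketene acetal, as in the standard preparation of 1,3-dialkoxy-1-silyloxydienes; allylic strain should hold the arylmethyl group away from C2, which sets the 3Z geometry.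

Step 13
Reactants: 21 benzyl alcohol
Product: 22 benzyl (E)-1,2-dichlorovinyl ether
Conditions: KH, THF, 0 °C; Cl2C=CHCl, −50 °C → rt
Reagents that add atoms: trichloroethylene ClC=C(Cl)Cl
Why: Alkoxide addition to dichloroacetylene generated in the flask from trichloroethylene, an established entry to 1,2-dichlorovinyl ethers in which anti addition gives the E isomer.

Step 14
Reactants: 22 benzyl (E)-1,2-dichlorovinyl ether
Product: 25 1-(benzyloxy)hex-1-yn-3-one, via chloroalkynyl ether 23 (not isolated), via lithium acetylide 24 (not isolated)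
Conditions: n-BuLi (2.2 equiv), THF, −78 °C; n-PrC(O)N(OMe)Me, −78 → −30 °C; AcOH, −78 °C
Reagents that add atoms: N-methoxy-N-methylbutanamide CCCC(=O)N(C)OC
Why: Elimination and chlorine–lithium exchange give the lithium alkoxyacetylide, and Weinreb ketone synthesis stops at the ynone because the chelated tetrahedral adduct survives until the cold acidic quench, which also keeps the freed amine from adding to the ynone.

Step 15
Reactants: 20 (1Z,3Z)-5-Ar-1,3-dimethoxy-2-methyl-1-(trimethylsilyloxy)penta-1,3-diene; 25 1-(benzyloxy)hex-1-yn-3-one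
Product: 28 1-[3-(Ar-methyl)-2-(benzyloxy)-6-hydroxy-4-methoxy-5-methylphenyl]butan-1-one, via cycloadduct 26 (not isolated), via aryl silyl ether 27 (not isolated)
Conditions: 25 (1.5 equiv), PhMe, 45 °C; then 1 M HCl, THF, 0 °C → rt
Reagents that add atoms: none
Why: Proposed new method: the C4 terminus of diene 20, which carries the largest HOMO coefficient because both the C3 methoxy and the ketene acetal oxygens push electron density onto it, bonds to the benzyloxy-bearing alkyne carbon of 25 (β to the ketone), and the allenolate carbon then bonds to the ketene acetal carbon C1, either in one asynchronous (4+2) event or as Mukaiyama–Michael addition followed by 6-exo-trig closure onto the silyloxocarbenium ion; acid then removes methanol across C1/C4 and hydrolyses the aryl silyl ether to the c4 hydroxyl. The closest known reaction type is the Diels–Alder reaction and aromatization of 1,3-dialkoxy-1-silyloxybutadienes with acetylenic ketones, acetylenic esters and quinones, which has not been shown for a 2,4-disubstituted diene paired with a 1-alkoxy ynone to give a hexasubstituted benzene. Ring C is closed as a six-membered carbocycle by intermolecular (4+2) annulation that forms c1–c2 and c3–c4. The two sp3 centres of cycloadduct 26 are lost on aromatization, so no stereocontrol is required. The step needs regioselectivity, which the pairing of the nucleophilic diene terminus with the β-carbon of the ynone secures, and a reachable s-cis diene, which the 3Z geometry secures by placing the arylmethyl group outward. The single enol methyl ether of the diene fixes the position of the c6 methoxy, and the temperature is kept at 45 °C so that the benzyl ynol ether does not rearrange before it reacts.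

Step 16
Reactants: 28 1-[3-(Ar-methyl)-2-(benzyloxy)-6-hydroxy-4-methoxy-5-methylphenyl]butan-1-one
Product: 29 1-[2,6-dihydroxy-4-methoxy-3-methyl-5-({2,4,6-trihydroxy-3-[(2,6-dihydroxy-4-methoxy-3-methylphenyl)methyl]phenyl}methyl)phenyl]butan-1-one
Conditions: H2 (1 atm), Pd/C, EtOAc/MeOH, rt; filtered under argon and used at once
Reagents that add atoms: none
Why: Catalytic hydrogenolysis of six benzyl aryl ethers under neutral conditions, which should leave the hydrogen-bonded aryl ketone, both methyl ethers and the diarylmethane links untouched.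

Step 17
Reactants: 29 the heptaphenol of step 16
Product: 30 1-[2,4,6-trihydroxy-3-{[3-butanoyl-2,6-dihydroxy-4-methoxy-5-methylphenyl]methyl}-5-{[3-butanoyl-2,4-dihydroxy-6-methoxy-5-methylphenyl]methyl}phenyl]butan-1-one (target, CNP0171986.0)
Conditions: n-PrCO2H (excess), BF3·OEt2, 60 °C, argon; then aq. NaOAc
Reagents that add atoms: butanoic acid CCCC(=O)O
Why: Friedel–Crafts C-acylation of phloroglucinol rings with a carboxylic acid and BF3·OEt2 (any O-butyrate should undergo Fries rearrangement in the same medium); rings B and A each have exactly one unsubstituted carbon and ring C has none, so the two butyryl groups can only go where the target has them.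

Compound list
1 | 2-methylphloroglucinol | Cc1c(O)cc(O)cc1O | starting material
2 | N,N-dimethyl(2,4,6-trihydroxy-3-methylbenzylidene)iminium chloride (not isolated) | C[N+](C)=Cc1c(O)c(C)c(O)cc1O.[Cl-] | intermediate
3 | 2,4,6-trihydroxy-3-methylbenzaldehyde | O=Cc1c(O)c(C)c(O)cc1O | intermediate
4 | 2,6-dihydroxy-4-methoxy-3-methylbenzaldehyde | O=Cc1c(O)c(C)c(OC)cc1O | intermediate
5 | 2,6-bis(benzyloxy)-4-methoxy-3-methylbenzaldehyde | O=Cc1c(OCc2ccccc2)c(C)c(OC)cc1OCc1ccccc1 | intermediate
6 | phloroglucinol | Oc1cc(O)cc(O)c1 | starting material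
7 | 1,3,5-tris(benzyloxy)benzene | c1ccc(COc2cc(OCc3ccccc3)cc(OCc3ccccc3)c2)cc1 | intermediate
8 | 1,3,5-tris(benzyloxy)-2,4-dibromobenzene | Brc1c(OCc2ccccc2)cc(OCc2ccccc2)c(Br)c1OCc1ccccc1 | intermediate
9 | [2,4,6-tris(benzyloxy)-3-bromophenyl]lithium (not isolated) | [Li]c1c(OCc2ccccc2)cc(OCc2ccccc2)c(Br)c1OCc1ccccc1 | intermediate
10 | [2,6-bis(benzyloxy)-4-methoxy-3-methylphenyl][2,4,6-tris(benzyloxy)-3-bromophenyl]methanol (racemic) | OC(c1c(OCc2ccccc2)cc(OCc2ccccc2)c(Br)c1OCc1ccccc1)c1c(OCc2ccccc2)c(C)c(OC)cc1OCc1ccccc1 | intermediate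
11 | 2-{[2,6-bis(benzyloxy)-4-methoxy-3-methylphenyl]methyl}-1,3,5-tris(benzyloxy)-4-bromobenzene (ArBr) | Brc1c(OCc2ccccc2)cc(OCc2ccccc2)c(Cc2c(OCc3ccccc3)c(C)c(OC)cc2OCc2ccccc2)c1OCc1ccccc1 | intermediate
12 | [3-{[2,6-bis(benzyloxy)-4-methoxy-3-methylphenyl]methyl}-2,4,6-tris(benzyloxy)phenyl]lithium (ArLi, not isolated) | [Li]c1c(OCc2ccccc2)cc(OCc2ccccc2)c(Cc2c(OCc3ccccc3)c(C)c(OC)cc2OCc2ccccc2)c1OCc1ccccc1 | intermediate
13 | 3-{[2,6-bis(benzyloxy)-4-methoxy-3-methylphenyl]methyl}-2,4,6-tris(benzyloxy)benzaldehyde (ArCHO) | O=Cc1c(OCc2ccccc2)cc(OCc2ccccc2)c(Cc2c(OCc3ccccc3)c(C)c(OC)cc2OCc2ccccc2)c1OCc1ccccc1 | intermediate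
14 | methyl 2-methyl-3-oxobutanoate | CC(=O)C(C)C(=O)OC | starting material
15 | sodium lithium dianion of methyl 2-methyl-3-oxobutanoate (not isolated) | C=C([O-])C(C)=C([O-])OC.[Li+].[Na+] | intermediate
16 | methyl 5-Ar-5-hydroxy-2-methyl-3-oxopentanoate (mixture of diastereomers) | COC(=O)C(C)C(=O)CC(O)c1c(OCc2ccccc2)cc(OCc2ccccc2)c(Cc2c(OCc3ccccc3)c(C)c(OC)cc2OCc2ccccc2)c1OCc1ccccc1 | intermediate
17 | methyl 5-Ar-2-methyl-3-oxopentanoate (racemic) | COC(=O)C(C)C(=O)CCc1c(OCc2ccccc2)cc(OCc2ccccc2)c(Cc2c(OCc3ccccc3)c(C)c(OC)cc2OCc2ccccc2)c1OCc1ccccc1 | intermediate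
18 | methyl (2E)-5-Ar-3-methoxy-2-methylpent-2-enoate | COC(=O)/C(C)=C(/OC)CCc1c(OCc2ccccc2)cc(OCc2ccccc2)c(Cc2c(OCc3ccccc3)c(C)c(OC)cc2OCc2ccccc2)c1OCc1ccccc1 | intermediate
19 | lithium (1E,3Z)-5-Ar-1,3-dimethoxy-2-methylpenta-1,3-dien-1-olate (not isolated) | CO/C([O-])=C(C)/C(OC)=C/Cc1c(OCc2ccccc2)c(Cc2c(OCc3ccccc3)c(C)c(OC)cc2OCc2ccccc2)c(OCc2ccccc2)cc1OCc1ccccc1.[Li+] | intermediate
20 | (1Z,3Z)-5-Ar-1,3-dimethoxy-2-methyl-1-(trimethylsilyloxy)penta-1,3-diene | CO/C(O[Si](C)(C)C)=C(C)/C(OC)=C/Cc1c(OCc2ccccc2)c(Cc2c(OCc3ccccc3)c(C)c(OC)cc2OCc2ccccc2)c(OCc2ccccc2)cc1OCc1ccccc1 | intermediate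
21 | benzyl alcohol | OCc1ccccc1 | starting material
22 | benzyl (E)-1,2-dichlorovinyl ether | Cl/C=C(/Cl)OCc1ccccc1 | intermediate
23 | benzyl chloroethynyl ether (not isolated) | ClC#COCc1ccccc1 | intermediate
24 | lithium (benzyloxy)acetylide (not isolated) | [Li]C#COCc1ccccc1 | intermediate
25 | 1-(benzyloxy)hex-1-yn-3-one | CCCC(=O)C#COCc1ccccc1 | intermediate
26 | 1-[3-(Ar-methyl)-2-(benzyloxy)-4,6-dimethoxy-5-methyl-6-(trimethylsilyloxy)cyclohexa-1,4-dien-1-yl]butan-1-one (mixture of diastereomers, not isolated) | CCCC(=O)C1=C(OCc2ccccc2)C(Cc2c(OCc3ccccc3)c(Cc3c(OCc4ccccc4)c(C)c(OC)cc3OCc3ccccc3)c(OCc3ccccc3)cc2OCc2ccccc2)C(OC)=C(C)C1(OC)O[Si](C)(C)C | intermediate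
27 | 1-[3-(Ar-methyl)-2-(benzyloxy)-4-methoxy-5-methyl-6-(trimethylsilyloxy)phenyl]butan-1-one (not isolated) | CCCC(=O)c1c(O[Si](C)(C)C)c(C)c(OC)c(Cc2c(OCc3ccccc3)c(Cc3c(OCc4ccccc4)c(C)c(OC)cc3OCc3ccccc3)c(OCc3ccccc3)cc2OCc2ccccc2)c1OCc1ccccc1 | intermediate
28 | 1-[3-(Ar-methyl)-2-(benzyloxy)-6-hydroxy-4-methoxy-5-methylphenyl]butan-1-one | CCCC(=O)c1c(O)c(C)c(OC)c(Cc2c(OCc3ccccc3)c(Cc3c(OCc4ccccc4)c(C)c(OC)cc3OCc3ccccc3)c(OCc3ccccc3)cc2OCc2ccccc2)c1OCc1ccccc1 | intermediate
29 | 1-[2,6-dihydroxy-4-methoxy-3-methyl-5-({2,4,6-trihydroxy-3-[(2,6-dihydroxy-4-methoxy-3-methylphenyl)methyl]phenyl}methyl)phenyl]butan-1-one | CCCC(=O)c1c(O)c(C)c(OC)c(Cc2c(O)c(Cc3c(O)c(C)c(OC)cc3O)c(O)cc2O)c1O | intermediate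
30 | 1-[2,4,6-trihydroxy-3-{[3-butanoyl-2,6-dihydroxy-4-methoxy-5-methylphenyl]methyl}-5-{[3-butanoyl-2,4-dihydroxy-6-methoxy-5-methylphenyl]methyl}phenyl]butan-1-one | CCCC(=O)c1c(O)c(Cc2c(O)c(C)c(OC)c(C(=O)CCC)c2O)c(O)c(Cc2c(O)c(C(=O)CCC)c(O)c(C)c2OC)c1O | target

Total step count: 17.
Longest linear sequence: 13 steps (1, 2, 3, 6, 7, 8, 9, 10, 11, 12, 15, 16, 17).

Steps most likely to fail

Step 15 (Proposed new method). The diene may be protonated or hydrolysed before it reacts. It may also add to the ynone in open-chain fashion or by (2+2) at the ketene acetal without closing the ring. The benzyl ynol ether may rearrange on warming. The adduct may aromatize by loss of silanol, which would leave a methyl ether at c4. The fallback uses known chemistry and builds ring C as a preformed acylphloroglucinol that is joined through the methylene bridge. It sets out from aldehyde 13, with 1 as the source of ring C, and comes back to the route at 29. Aldehyde 13 would be reduced (NaBH4, THF/MeOH) to [3-{[2,6-bis(benzyloxy)-4-methoxy-3-methylphenyl]methyl}-2,4,6-tris(benzyloxy)phenyl]methanol F1. In parallel, 1 would be C-butyrylated (butanoic acid, BF3·OEt2) to 1-(2,4,6-trihydroxy-3-methylphenyl)butan-1-one F2, which would be methylated at the hydroxyl para to the ketone (Me2SO4, K2CO3, acetone) to 1-(2,6-dihydroxy-4-methoxy-3-methylphenyl)butan-1-one F3. Acid-catalysed Friedel–Crafts benzylation of an excess of F3 by F1 (cat. TsOH, CH2Cl2, 0 °C) can only occur at the single free ring carbon of F3 and should give 1-[3-(Ar-methyl)-2,6-dihydroxy-4-methoxy-5-methylphenyl]butan-1-one F4. Hydrogenolysis (H2, Pd/C) would then give 29, ready for step 17.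

Step 17. Ipso protonation of the two unacylated, very electron-rich rings may break and scramble the methylene bridges in the acidic medium. The second acylation may stall, O-butyrates may persist, and 29 may oxidize in air. The fallback reverses the order of events: it sets out from 28 and comes back at 30. Friedel–Crafts acylation of the still protected compound (butanoyl chloride, TiCl4, CH2Cl2, −40 → 0 °C) at the one free carbon of ring B and of ring A should give 1-[3-(Ar-methyl)-2-(benzyloxy)-6-hydroxy-4-methoxy-5-methylphenyl]butan-1-one carrying a butanoyl group on the free carbon of each of rings B and A F5. Any benzyl ether lost to the Lewis acid next to a new ketone does no harm. Neutral hydrogenolysis (H2, Pd/C, EtOAc/MeOH) would then deliver 30 as the last step.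

Step 6. Exchange may occur twice or not at all. The aryllithium may be quenched by proton transfer from a benzylic OCH2 group, followed by Wittig rearrangement. Addition between two doubly ortho-substituted partners may be slow. The fallback replaces the carbanion addition by an electrophilic substitution: it sets out from 5 and 7 and comes back at 11. Aldehyde 5 would be reduced (NaBH4, MeOH) to [2,6-bis(benzyloxy)-4-methoxy-3-methylphenyl]methanol F6, and 7 would be monobrominated (NBS, 1.0 equiv, CH2Cl2, −20 °C) to 1,3,5-tris(benzyloxy)-2-bromobenzene F7. Acid-catalysed Friedel–Crafts benzylation of an excess of F7 by F6 (cat. TsOH, CH2Cl2, 0 °C) at one of its two equivalent free carbons should give 11 directly, so that steps 5 to 7 are bypassed.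

Further compounds
F1 | step 15 | [3-{[2,6-bis(benzyloxy)-4-methoxy-3-methylphenyl]methyl}-2,4,6-tris(benzyloxy)phenyl]methanol | OCc1c(OCc2ccccc2)cc(OCc2ccccc2)c(Cc2c(OCc3ccccc3)c(C)c(OC)cc2OCc2ccccc2)c1OCc1ccccc1
F2 | step 15 | 1-(2,4,6-trihydroxy-3-methylphenyl)butan-1-one | CCCC(=O)c1c(O)cc(O)c(C)c1O
F3 | step 15 | 1-(2,6-dihydroxy-4-methoxy-3-methylphenyl)butan-1-one | CCCC(=O)c1c(O)cc(OC)c(C)c1O
F4 | step 15 | 1-[3-(Ar-methyl)-2,6-dihydroxy-4-methoxy-5-methylphenyl]butan-1-one | CCCC(=O)c1c(O)c(C)c(OC)c(Cc2c(OCc3ccccc3)c(Cc3c(OCc4ccccc4)c(C)c(OC)cc3OCc3ccccc3)c(OCc3ccccc3)cc2OCc2ccccc2)c1O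
F5 | step 17 | 28 carrying a butanoyl group on the free ring carbon of ring B and of ring A | CCCC(=O)c1c(O)c(C)c(OC)c(Cc2c(OCc3ccccc3)c(Cc3c(OCc4ccccc4)c(C)c(OC)c(C(=O)CCC)c3OCc3ccccc3)c(OCc3ccccc3)c(C(=O)CCC)c2OCc2ccccc2)c1OCc1ccccc1
F6 | step 6 | [2,6-bis(benzyloxy)-4-methoxy-3-methylphenyl]methanol | OCc1c(OCc2ccccc2)c(C)c(OC)cc1OCc1ccccc1
F7 | step 6 | 1,3,5-tris(benzyloxy)-2-bromobenzene | Brc1c(OCc2ccccc2)cc(OCc2ccccc2)cc1OCc1ccccc1
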